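**Retrosynthetic overview**

1. Numbering: C1 ester carbon, C2, dioxane C3–C6, linker C7–C8, decalin C9, C10=C11, C12, C13, gem-dimethyl C14, C15–C17, angular C18. The strategy rests on ring B (C9, C10 with its methyl, C11, C12, C13, C18) plus C14 being (S)-carvone carbon for carbon: C13 is the carvone stereocentre and the carvone enone is the C9 ketone with the C10=C11 alkene.
2. Ring A is closed by the C14–C15 bond: the tertiary C14 cation of a doubly α′-alkylated carvone hydrate is captured by a (Z)-vinylsilane (C15=C16); C18–C17 comes from the second alkylation.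
3. C7–C8 is cut as a C7=C8 Julia–Kocienski olefin (then diimide): a C8 tetrazolyl sulfone (C9 ketone → methylene → hydroboration) plus a C1–C7 1,2-dioxane aldehyde.
4. Dioxane ring: O–C3 by SN2 closure of a C6 tertiary hydroperoxide onto a C3 mesylate (inversion); C6–OOH by perhydrolysis of an asymmetric epoxide (inversion); C2/C3 by a syn-aldol on an aldehyde from geranyl acetate.
5. Ring order: ring B (carvone) → ring A (key step); the dioxane ring is made in a separate branch; union, then C1 is taken to the methyl ester.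

Key step: step 7

Assumption: L-(+)-diethyl tartrate is taken to epoxidize allylic alcohol 25 in the same facial sense as it does geraniol, i.e. to give the (2S,3S)-type epoxy alcohol.

**Decalin branch**

Step 1
Reactants: 1 (S)-(+)-carvone
Product: 2 (5S)-5-(2-hydroxypropan-2-yl)-2-methylcyclohex-2-en-1-one (carvone hydrate)
Conditions: Co(acac)2 (cat.), PhSiH3, O2 (1 atm), THF, rt
Reagents that add atoms: dioxygen, O=O
Why: Mukaiyama hydration (metal-hydride H-atom transfer, O2 trapping, reduction) should add water in the Markovnikov sense to the electron-rich 1,1-disubstituted isopropenyl group and leave the conjugated enone and the C13 stereocentre untouched.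

Step 2
Reactants: 2 carvone hydrate
Product: 3 (5S)-2-methyl-5-{2-[(trimethylsilyl)oxy]propan-2-yl}cyclohex-2-en-1-one
Conditions: TMSCl, imidazole, DMF, rt
Reagents that add atoms: chlorotrimethylsilane, C[Si](C)(C)Cl
Why: O-silylation masks the tertiary alcohol so that only the ketone enolate reacts in the two alkylations.

Step 3
Reactants: 3 silyl ether of carvone hydrate
Product: 4 (5S)-2,6-dimethyl-5-{2-[(trimethylsilyl)oxy]propan-2-yl}cyclohex-2-en-1-one (C6 epimers, methyl trans to the C5 group expected as the major one)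
Conditions: LDA, THF, −78 °C; MeI, −78 → 0 °C
Reagents that add atoms: iodomethane, CI
Why: Kinetic α′-deprotonation of the enone followed by enolate methylation installs the future C18 methyl; the configuration of this centre is erased again in step 6.

Step 4
Reactants: 5 3-(trimethylsilyl)prop-2-yn-1-ol
Product: 6 (Z)-3-(trimethylsilyl)prop-2-en-1-ol
Conditions: H2 (1 atm), P-2 Ni [Ni(OAc)2, NaBH4], ethylenediamine, EtOH, rt
Reagents that add atoms: none
Why: Syn semi-hydrogenation of the silylalkyne on a poisoned nickel surface should give the (Z)-vinylsilane.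

Step 5
Reactants: 6 (Z)-3-(trimethylsilyl)prop-2-en-1-ol
Product: 7 (Z)-(3-bromoprop-1-en-1-yl)trimethylsilane
Conditions: CBr4, PPh3, CH2Cl2, 0 °C
Reagents that add atoms: tetrabromomethane, BrC(Br)(Br)Br
Why: Appel bromination converts the primary allylic alcohol into the bromide under neutral conditions that keep the Z geometry and the C–Si bond.

Step 6
Reactants: 4 α′-methyl ketone; 7 (Z)-silylallyl bromide
Product: 9 (5S,6R)-5-(2-hydroxypropan-2-yl)-2,6-dimethyl-6-[(2Z)-3-(trimethylsilyl)prop-2-en-1-yl]cyclohex-2-en-1-one, via bis-silyl ketone 8 (not isolated)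
Conditions: LDA, THF, −78 → −20 °C; 7, DMPU, −78 → 0 °C; then 1 M HCl, THF, rt
Reagents that add atoms: none
Why: Enolate alkylation in which the allylic bromide enters anti to the bulky C13 substituent, so C17 ends up trans to C14 and the methyl cis (this sets C18); dilute acid then cleaves the tertiary O–SiMe3 group while the vinylsilane survives.

Step 7
Reactants: 9 hydroxy vinylsilane (cyclization precursor)
Product: 10 (4aR,8aR)-2,5,5,8a-tetramethyl-4a,5,8,8a-tetrahydronaphthalen-1(4H)-one (trans-fused dienone)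
Conditions: TiCl4, 2,6-di-tert-butyl-4-methylpyridine, CH2Cl2, −78 → −20 °C
Reagents that add atoms: none
Why: TiCl4 ionizes the tertiary C14–OH to the dimethyl-substituted C14 cation, which the (Z)-vinylsilane attacks through its silicon-bearing carbon C15; the C16 cation so formed is β to silicon and collapses by loss of the silyl group to the C15=C16 alkene (ipso substitution). The closest known reaction type is the vinylsilane-terminated cation–olefin cyclization of tertiary carbocations. Ring A closes in a 6-endo-trig, chair-like mode with respect to the vinylsilane, and because the C13–C14 and C18–C17 bonds are trans and become diequatorial on the carvone ring, only the trans-fused decalin can form. No stereocentre is created: C13 comes from carvone and C18 from step 6. The step needs regiocontrol (attack at C15, not C16, i.e. a six- and not a five-membered ring), secured by β-silyl stabilisation and by the Z geometry that places silicon where the new bond forms; it also needs cyclization to outrun E1 proton loss and protodesilylation, which low temperature and the hindered base favour, while the hindered enone is too poor an electrophile to interfere.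

Step 8
Reactants: 10 dienone
Product: 11 (4aR,8aR)-2,5,5,8a-tetramethyl-4a,5,6,7,8,8a-hexahydronaphthalen-1(4H)-one
Conditions: H2 (1 atm), RhCl(PPh3)3 (cat.), benzene, rt
Reagents that add atoms: none
Why: Homogeneous hydrogenation with Wilkinson's catalyst reduces the cis-disubstituted C15=C16 alkene and should not touch the trisubstituted, conjugated C10=C11 alkene.

Step 9
Reactants: 11 decalin enone
Product: 12 (4aR,8aR)-2,5,5,8a-tetramethyl-1-methylidene-1,4,4a,5,6,7,8,8a-octahydronaphthalene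
Conditions: Tebbe reagent, pyridine (cat.), THF/toluene, −40 °C → rt
Reagents that add atoms: Tebbe reagent, C[Al-]1(C)C[Ti](C2C=CC=C2)(C2C=CC=C2)[Cl+]1
Why: Titanium-carbene (Tebbe) methylenation is non-basic and tolerates the hindered C9 ketone flanked by the quaternary C18, giving the 1,3-diene without enolization toward C12.

Step 10
Reactants: 12 diene
Product: 14 [(1R,4aR,8aR)-2,5,5,8a-tetramethyl-1,4,4a,5,6,7,8,8a-octahydronaphthalen-1-yl]methanol (ent-drimenol), via B-alkyl-9-BBN borane 13 (not isolated)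
Conditions: 9-BBN, THF, 0 °C → rt; then NaOH, 30% H2O2, 0 °C → rt
Reagents that add atoms: 9-borabicyclo[3.3.1]nonane, B1C2CCCC1CCC2; hydrogen peroxide, OO
Why: Hydroboration–oxidation places boron on the terminal C8 of the 1,1-disubstituted alkene and delivers hydrogen to C9 from the face anti to the axial C18 methyl, which sets C9 with the CH2OH arm cis to that methyl; the hindered trisubstituted C10=C11 alkene should not react with 9-BBN.

Step 11
Reactants: 14 ent-drimenol
Product: 15 5-({[(1R,4aR,8aR)-2,5,5,8a-tetramethyl-1,4,4a,5,6,7,8,8a-octahydronaphthalen-1-yl]methyl}sulfanyl)-1-phenyl-1H-tetrazole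
Conditions: 1-phenyl-1H-tetrazole-5-thiol, PPh3, DIAD, THF, 0 °C → rt
Reagents that add atoms: 1-phenyl-1H-tetrazole-5-thiol, Sc1nnnn1-c1ccccc1
Why: Mitsunobu thioetherification of the primary alcohol with the acidic tetrazole thiol forms the C8–S bond without touching C9.

Step 12
Reactants: 15 tetrazolyl sulfide
Product: 16 5-({[(1R,4aR,8aR)-2,5,5,8a-tetramethyl-1,4,4a,5,6,7,8,8a-octahydronaphthalen-1-yl]methyl}sulfonyl)-1-phenyl-1H-tetrazole
Conditions: (NH4)6Mo7O24·4H2O (cat.), 30% H2O2, EtOH, 0 °C → rt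
Reagents that add atoms: hydrogen peroxide, OO
Why: Molybdate-catalysed peroxide oxidation takes the sulfide to the sulfone and is mild enough to spare the trisubstituted alkene.

**Dioxane branch**

Step 13
Reactants: 17 geranyl acetate
Product: 18 (2E)-5-(3,3-dimethyloxiran-2-yl)-3-methylpent-2-en-1-yl acetate (6,7-epoxygeranyl acetate, racemic at the epoxide)
Conditions: mCPBA (1 equiv), NaHCO3, CH2Cl2, 0 °C
Reagents that add atoms: 3-chloroperbenzoic acid, OOC(=O)c1cccc(Cl)c1
Why: Peracid epoxidation goes to the distal, more electron-rich trisubstituted alkene because the allylic acetate deactivates the other one.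

Step 14
Reactants: 18 6,7-epoxygeranyl acetate
Product: 19 (2E)-3-methyl-6-oxohex-2-en-1-yl acetate
Conditions: H5IO6, THF/Et2O, 0 °C
Reagents that add atoms: none
Why: Periodic acid opens the epoxide and cleaves the resulting glycol in one operation (oxidative glycol cleavage), releasing acetone and leaving the C3 aldehyde with the (E)-alkene and the acetate intact.

Step 15
Reactants: 19 aldehyde; 20 (4S)-4-benzyl-3-propanoyl-1,3-oxazolidin-2-one
Product: 21 (2E,6R,7S)-8-[(4S)-4-benzyl-2-oxo-1,3-oxazolidin-3-yl]-6-hydroxy-3,7-dimethyl-8-oxooct-2-en-1-yl acetate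
Conditions: 20, Bu2BOTf, iPr2NEt, CH2Cl2, 0 °C; 19, −78 → 0 °C; pH 7 buffer, MeOH, 30% H2O2
Reagents that add atoms: none
Why: Evans syn-aldol: the (Z)-boron enolate reacts through a closed chair transition state on the face left open by the benzyl group, which sets C2 and C3 as the (2S,3R) syn pair needed before the later inversion at C3.

Step 16
Reactants: 21 aldol adduct
Product: 22 (2E,6R,7R)-6,8-dihydroxy-3,7-dimethyloct-2-en-1-yl acetate
Conditions: NaBH4, THF/H2O, 0 °C → rt
Reagents that add atoms: none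
Why: Borohydride in wet THF reductively cleaves the activated N-acyl oxazolidinone to the C1 primary alcohol and should leave the less electrophilic acetate in place.

Step 17
Reactants: 22 diol
Product: 23 (2E,6R,7R)-8-[(tert-butyldiphenylsilyl)oxy]-6-hydroxy-3,7-dimethyloct-2-en-1-yl acetate
Conditions: TBDPSCl, imidazole, CH2Cl2, 0 °C
Reagents that add atoms: tert-butyl(chloro)diphenylsilane, CC(C)(C)[Si](Cl)(c1ccccc1)c1ccccc1
Why: The bulky silyl chloride silylates the primary C1 hydroxyl selectively over the secondary C3 hydroxyl.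

Step 18
Reactants: 23 C1 silyl ether
Product: 24 (2E,6R,7R)-8-[(tert-butyldiphenylsilyl)oxy]-3,7-dimethyl-6-[(methylsulfonyl)oxy]oct-2-en-1-yl acetate
Conditions: MsCl, Et3N, CH2Cl2, 0 °C
Reagents that add atoms: methanesulfonyl chloride, CS(=O)(=O)Cl
Why: Sulfonylation turns the C3 hydroxyl into a leaving group with retention, ready for the later SN2 ring closure.

Step 19
Reactants: 24 mesylate acetate
Product: 25 (2R,3R,6E)-1-[(tert-butyldiphenylsilyl)oxy]-8-hydroxy-2,6-dimethyloct-6-en-3-yl methanesulfonate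
Conditions: K2CO3 (cat.), MeOH, 0 °C
Reagents that add atoms: none
Why: Mild transesterification removes the acetate and frees the allylic alcohol; the secondary mesylate and the silyl ether are stable to these conditions.

Step 20
Reactants: 25 allylic alcohol
Product: 26 (2R,3R)-1-[(tert-butyldiphenylsilyl)oxy]-5-[(2S,3S)-3-(hydroxymethyl)-2-methyloxiran-2-yl]-2-methylpentan-3-yl methanesulfonate
Conditions: Ti(OiPr)4, L-(+)-DET, t-BuOOH, 4 Å MS, CH2Cl2, −20 °C
Reagents that add atoms: tert-butyl hydroperoxide, CC(C)(C)OO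
Why: Sharpless asymmetric epoxidation of the geraniol-type (E)-trisubstituted allylic alcohol: the tartrate-titanium complex delivers oxygen to one alkene face and so fixes C6 (and C7) in the (S,S) sense, as with geraniol.

Step 21
Reactants: 26 epoxy alcohol
Product: 27 (2R,3R,6R,7S)-1-[(tert-butyldiphenylsilyl)oxy]-6-hydroperoxy-7,8-dihydroxy-2,6-dimethyloctan-3-yl methanesulfonate
Conditions: anhydrous ethereal H2O2, phosphomolybdic acid (cat.), Et2O, rt
Reagents that add atoms: hydrogen peroxide, OO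
Why: Acid-catalysed perhydrolysis of the trisubstituted epoxide: H2O2 attacks the more substituted carbon C6 in a loose SN2 opening with inversion, so C6 gets its peroxy oxygen in the configuration of the target.

Step 22
Reactants: 27 hydroperoxy diol mesylate
Product: 28 (1S)-1-[(3R,6S)-6-{(2R)-1-[(tert-butyldiphenylsilyl)oxy]propan-2-yl}-3-methyl-1,2-dioxan-3-yl]ethane-1,2-diol
Conditions: KOtBu (1.05 equiv), 18-crown-6, THF, 0 °C
Reagents that add atoms: none
Why: The hydroperoxide is the most acidic site, and its anion displaces the C3 mesylate in a 6-exo-tet SN2 closure (intramolecular hydroperoxide alkylation) with inversion, which converts the syn-aldol pair into the C2/C3 configuration of the target and closes the dioxane ring.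

Step 23
Reactants: 28 dioxane diol
Product: 29 (3R,6S)-6-{(2R)-1-[(tert-butyldiphenylsilyl)oxy]propan-2-yl}-3-methyl-1,2-dioxane-3-carbaldehyde
Conditions: NaIO4, THF/H2O, 0 °C → rt
Reagents that add atoms: none
Why: Periodate glycol cleavage removes the terminal carbon as formaldehyde and leaves the non-enolizable C7 aldehyde on the quaternary C6; the dialkyl peroxide is inert to periodate.

**Union and end game**

Step 24
Reactants: 16 decalin tetrazolyl sulfone; 29 dioxane aldehyde
Product: 30 tert-butyl{(2R)-2-[(3S,6R)-6-methyl-6-{(E)-2-[(1R,4aR,8aR)-2,5,5,8a-tetramethyl-1,4,4a,5,6,7,8,8a-octahydronaphthalen-1-yl]ethenyl}-1,2-dioxan-3-yl]propoxy}diphenylsilane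
Conditions: KHMDS added to 16 + 29, THF, −78 °C → rt
Reagents that add atoms: none
Why: Julia–Kocienski olefination under Barbier conditions: the C8 sulfonyl anion adds to the non-enolizable aldehyde as it forms, and Smiles rearrangement with loss of SO2 and tetrazolate gives the C7=C8 alkene, whose geometry is irrelevant because it is reduced next.

Step 25
Reactants: 30 C7=C8 alkene
Product: 31 tert-butyl{(2R)-2-[(3S,6S)-6-methyl-6-{2-[(1R,4aR,8aR)-2,5,5,8a-tetramethyl-1,4,4a,5,6,7,8,8a-octahydronaphthalen-1-yl]ethyl}-1,2-dioxan-3-yl]propoxy}diphenylsilane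
Conditions: KO2CN=NCO2K (excess), AcOH, CH2Cl2/MeOH, 0 °C → rt, repeated until complete
Reagents that add atoms: none
Why: Diimide reduction transfers H2 concertedly to the disubstituted C7=C8 alkene, reacts much more slowly with the trisubstituted C10=C11 alkene and does not cleave the O–O bond.

Step 26
Reactants: 31 silyl ether
Product: 32 (2R)-2-[(3S,6S)-6-methyl-6-{2-[(1R,4aR,8aR)-2,5,5,8a-tetramethyl-1,4,4a,5,6,7,8,8a-octahydronaphthalen-1-yl]ethyl}-1,2-dioxan-3-yl]propan-1-ol
Conditions: TBAF, AcOH, THF, rt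
Reagents that add atoms: none
Why: Fluoride desilylation buffered with acetic acid frees the C1 alcohol without exposing the peroxide to strong base.

Step 27
Reactants: 32 primary alcohol
Product: 34 (2S)-2-[(3S,6S)-6-methyl-6-{2-[(1R,4aR,8aR)-2,5,5,8a-tetramethyl-1,4,4a,5,6,7,8,8a-octahydronaphthalen-1-yl]ethyl}-1,2-dioxan-3-yl]propanoic acid, via C1 aldehyde 33 (not isolated)
Conditions: TEMPO (cat.), PhI(OAc)2, MeCN/pH 7 buffer, rt
Reagents that add atoms: water, O
Why: Oxoammonium (TEMPO) oxidation takes the alcohol through the aldehyde hydrate to the acid under near-neutral conditions, which should avoid epimerization at C2 and β-elimination of the peroxide and spare the alkene.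

Step 28
Reactants: 34 carboxylic acid
Product: 35 methyl (2S)-2-[(3S,6S)-6-methyl-6-{2-[(1R,4aR,8aR)-2,5,5,8a-tetramethyl-1,4,4a,5,6,7,8,8a-octahydronaphthalen-1-yl]ethyl}-1,2-dioxan-3-yl]propanoate (target)
Conditions: TMSCHN2, MeOH/toluene, 0 °C
Reagents that add atoms: (trimethylsilyl)diazomethane, C[Si](C)(C)C=[N+]=[N-]
Why: Diazoalkane O-methylation esterifies the acid without base or acid that could touch C2 or the peroxide.

**Compound list**

1 | (S)-(+)-carvone | CC1=CC[C@@H](CC1=O)C(C)=C | starting material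
2 | (5S)-5-(2-hydroxypropan-2-yl)-2-methylcyclohex-2-en-1-one | CC1=CC[C@@H](CC1=O)C(C)(C)O | intermediate
3 | (5S)-2-methyl-5-{2-[(trimethylsilyl)oxy]propan-2-yl}cyclohex-2-en-1-one | CC1=CC[C@@H](CC1=O)C(C)(C)O[Si](C)(C)C | intermediate
4 | (5S)-2,6-dimethyl-5-{2-[(trimethylsilyl)oxy]propan-2-yl}cyclohex-2-en-1-one (C6 epimers) | O=C1C(C)=CC[C@H](C(C)(C)O[Si](C)(C)C)C1C | intermediate
5 | 3-(trimethylsilyl)prop-2-yn-1-ol | C[Si](C)(C)C#CCO | starting material
6 | (Z)-3-(trimethylsilyl)prop-2-en-1-ol | C[Si](C)(C)/C=C\CO | intermediate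
7 | (Z)-(3-bromoprop-1-en-1-yl)trimethylsilane | C[Si](C)(C)/C=C\CBr | intermediate
8 | (5S,6R)-2,6-dimethyl-6-[(2Z)-3-(trimethylsilyl)prop-2-en-1-yl]-5-{2-[(trimethylsilyl)oxy]propan-2-yl}cyclohex-2-en-1-one | O=C1C(C)=CC[C@H](C(C)(C)O[Si](C)(C)C)[C@@]1(C)C/C=C\[Si](C)(C)C | intermediate
9 | (5S,6R)-5-(2-hydroxypropan-2-yl)-2,6-dimethyl-6-[(2Z)-3-(trimethylsilyl)prop-2-en-1-yl]cyclohex-2-en-1-one | O=C1C(C)=CC[C@H](C(C)(C)O)[C@@]1(C)C/C=C\[Si](C)(C)C | intermediate
10 | (4aR,8aR)-2,5,5,8a-tetramethyl-4a,5,8,8a-tetrahydronaphthalen-1(4H)-one | O=C1C(C)=CC[C@@H]2C(C)(C)C=CC[C@@]12C | intermediate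
11 | (4aR,8aR)-2,5,5,8a-tetramethyl-4a,5,6,7,8,8a-hexahydronaphthalen-1(4H)-one | O=C1C(C)=CC[C@@H]2C(C)(C)CCC[C@@]12C | intermediate
12 | (4aR,8aR)-2,5,5,8a-tetramethyl-1-methylidene-1,4,4a,5,6,7,8,8a-octahydronaphthalene | C=C1C(C)=CC[C@@H]2C(C)(C)CCC[C@@]12C | intermediate
13 | 9-{[(1R,4aR,8aS)-2,5,5,8a-tetramethyl-1,4,4a,5,6,7,8,8a-octahydronaphthalen-1-yl]methyl}-9-borabicyclo[3.3.1]nonane | C(B1C2CCCC1CCC2)[C@@H]1C(C)=CC[C@@H]2C(C)(C)CCC[C@@]12C | intermediate
14 | [(1R,4aR,8aR)-2,5,5,8a-tetramethyl-1,4,4a,5,6,7,8,8a-octahydronaphthalen-1-yl]methanol (ent-drimenol) | OC[C@@H]1C(C)=CC[C@@H]2C(C)(C)CCC[C@@]12C | intermediate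
15 | 5-({[(1R,4aR,8aR)-2,5,5,8a-tetramethyl-1,4,4a,5,6,7,8,8a-octahydronaphthalen-1-yl]methyl}sulfanyl)-1-phenyl-1H-tetrazole | S(C[C@@H]1C(C)=CC[C@@H]2C(C)(C)CCC[C@@]12C)c1nnnn1-c1ccccc1 | intermediate
16 | 5-({[(1R,4aR,8aR)-2,5,5,8a-tetramethyl-1,4,4a,5,6,7,8,8a-octahydronaphthalen-1-yl]methyl}sulfonyl)-1-phenyl-1H-tetrazole | O=S(=O)(C[C@@H]1C(C)=CC[C@@H]2C(C)(C)CCC[C@@]12C)c1nnnn1-c1ccccc1 | intermediate
17 | geranyl acetate | CC(C)=CCC/C(C)=C/COC(C)=O | starting material
18 | (2E)-5-(3,3-dimethyloxiran-2-yl)-3-methylpent-2-en-1-yl acetate | CC1(C)OC1CC/C(C)=C/COC(C)=O | intermediate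
19 | (2E)-3-methyl-6-oxohex-2-en-1-yl acetate | O=CCC/C(C)=C/COC(C)=O | intermediate
20 | (4S)-4-benzyl-3-propanoyl-1,3-oxazolidin-2-one | CCC(=O)N1[C@@H](Cc2ccccc2)COC1=O | starting material
21 | (2E,6R,7S)-8-[(4S)-4-benzyl-2-oxo-1,3-oxazolidin-3-yl]-6-hydroxy-3,7-dimethyl-8-oxooct-2-en-1-yl acetate | O=C([C@@H](C)[C@H](O)CC/C(C)=C/COC(C)=O)N1[C@@H](Cc2ccccc2)COC1=O | intermediate
22 | (2E,6R,7R)-6,8-dihydroxy-3,7-dimethyloct-2-en-1-yl acetate | OC[C@@H](C)[C@H](O)CC/C(C)=C/COC(C)=O | intermediate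
23 | (2E,6R,7R)-8-[(tert-butyldiphenylsilyl)oxy]-6-hydroxy-3,7-dimethyloct-2-en-1-yl acetate | CC(C)(C)[Si](c1ccccc1)(c1ccccc1)OC[C@@H](C)[C@H](O)CC/C(C)=C/COC(C)=O | intermediate
24 | (2E,6R,7R)-8-[(tert-butyldiphenylsilyl)oxy]-3,7-dimethyl-6-[(methylsulfonyl)oxy]oct-2-en-1-yl acetate | CC(C)(C)[Si](c1ccccc1)(c1ccccc1)OC[C@@H](C)[C@H](OS(C)(=O)=O)CC/C(C)=C/COC(C)=O | intermediate
25 | (2R,3R,6E)-1-[(tert-butyldiphenylsilyl)oxy]-8-hydroxy-2,6-dimethyloct-6-en-3-yl methanesulfonate | CC(C)(C)[Si](c1ccccc1)(c1ccccc1)OC[C@@H](C)[C@H](OS(C)(=O)=O)CC/C(C)=C/CO | intermediate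
26 | (2R,3R)-1-[(tert-butyldiphenylsilyl)oxy]-5-[(2S,3S)-3-(hydroxymethyl)-2-methyloxiran-2-yl]-2-methylpentan-3-yl methanesulfonate | CC(C)(C)[Si](c1ccccc1)(c1ccccc1)OC[C@@H](C)[C@H](OS(C)(=O)=O)CC[C@]1(C)O[C@H]1CO | intermediate
27 | (2R,3R,6R,7S)-1-[(tert-butyldiphenylsilyl)oxy]-6-hydroperoxy-7,8-dihydroxy-2,6-dimethyloctan-3-yl methanesulfonate | CC(C)(C)[Si](c1ccccc1)(c1ccccc1)OC[C@@H](C)[C@H](OS(C)(=O)=O)CC[C@@](C)(OO)[C@@H](O)CO | intermediate
28 | (1S)-1-[(3R,6S)-6-{(2R)-1-[(tert-butyldiphenylsilyl)oxy]propan-2-yl}-3-methyl-1,2-dioxan-3-yl]ethane-1,2-diol | CC(C)(C)[Si](c1ccccc1)(c1ccccc1)OC[C@@H](C)[C@@H]1CC[C@@](C)(OO1)[C@@H](O)CO | intermediate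
29 | (3R,6S)-6-{(2R)-1-[(tert-butyldiphenylsilyl)oxy]propan-2-yl}-3-methyl-1,2-dioxane-3-carbaldehyde | CC(C)(C)[Si](c1ccccc1)(c1ccccc1)OC[C@@H](C)[C@@H]1CC[C@@](C)(OO1)C=O | intermediate
30 | tert-butyl{(2R)-2-[(3S,6R)-6-methyl-6-{(E)-2-[(1R,4aR,8aR)-2,5,5,8a-tetramethyl-1,4,4a,5,6,7,8,8a-octahydronaphthalen-1-yl]ethenyl}-1,2-dioxan-3-yl]propoxy}diphenylsilane | CC(C)(C)[Si](c1ccccc1)(c1ccccc1)OC[C@@H](C)[C@@H]1CC[C@](C)(/C=C/[C@@H]2C(C)=CC[C@@H]3C(C)(C)CCC[C@@]23C)OO1 | intermediate
31 | tert-butyl{(2R)-2-[(3S,6S)-6-methyl-6-{2-[(1R,4aR,8aR)-2,5,5,8a-tetramethyl-1,4,4a,5,6,7,8,8a-octahydronaphthalen-1-yl]ethyl}-1,2-dioxan-3-yl]propoxy}diphenylsilane | CC(C)(C)[Si](c1ccccc1)(c1ccccc1)OC[C@@H](C)[C@@H]1CC[C@](C)(CC[C@@H]2C(C)=CC[C@@H]3C(C)(C)CCC[C@@]23C)OO1 | intermediate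
32 | (2R)-2-[(3S,6S)-6-methyl-6-{2-[(1R,4aR,8aR)-2,5,5,8a-tetramethyl-1,4,4a,5,6,7,8,8a-octahydronaphthalen-1-yl]ethyl}-1,2-dioxan-3-yl]propan-1-ol | OC[C@@H](C)[C@@H]1CC[C@](C)(CC[C@@H]2C(C)=CC[C@@H]3C(C)(C)CCC[C@@]23C)OO1 | intermediate
33 | (2S)-2-[(3S,6S)-6-methyl-6-{2-[(1R,4aR,8aR)-2,5,5,8a-tetramethyl-1,4,4a,5,6,7,8,8a-octahydronaphthalen-1-yl]ethyl}-1,2-dioxan-3-yl]propanal | O=C[C@@H](C)[C@@H]1CC[C@](C)(CC[C@@H]2C(C)=CC[C@@H]3C(C)(C)CCC[C@@]23C)OO1 | intermediate
34 | (2S)-2-[(3S,6S)-6-methyl-6-{2-[(1R,4aR,8aR)-2,5,5,8a-tetramethyl-1,4,4a,5,6,7,8,8a-octahydronaphthalen-1-yl]ethyl}-1,2-dioxan-3-yl]propanoic acid | OC(=O)[C@@H](C)[C@@H]1CC[C@](C)(CC[C@@H]2C(C)=CC[C@@H]3C(C)(C)CCC[C@@]23C)OO1 | intermediate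
35 | methyl (2S)-2-[(3S,6S)-6-methyl-6-{2-[(1R,4aR,8aR)-2,5,5,8a-tetramethyl-1,4,4a,5,6,7,8,8a-octahydronaphthalen-1-yl]ethyl}-1,2-dioxan-3-yl]propanoate | COC(=O)[C@@H](C)[C@@H]1CC[C@](C)(CC[C@@H]2C(C)=CC[C@@H]3C(C)(C)CCC[C@@]23C)OO1 | target

**Step count**

Total: 28 steps. Longest linear sequence: 16 steps (steps 13–28, from geranyl acetate 17); the decalin branch from carvone 1 runs to 15 steps (steps 1–3, 6–12, 24–28).

**Steps most likely to fail**

1. Step 7 (cation–vinylsilane ring closure). The C14 cation may lose a proton to the isopropenyl or isopropylidene olefin, or the vinylsilane may be protodesilylated, before the weakly nucleophilic vinylsilane reaches the hindered cation. The fallback sets out from 4 and returns at 11, and uses a plain terminal alkene in protic acid, where proton loss is reversible. Ketone 4 would be alkylated with allyl bromide (LDA, THF, −78 °C) to the trimethylsilyl-protected 6-allyl-6-methyl ketone F1, with allyl again anti to the C13 group. Formic acid at rt would cleave the silyl ether, ionize C14 and close ring A by 6-endo attack of the terminal alkene carbon, the secondary C16 cation being trapped as the trans-decalin C16 formate F2. Methanolysis (K2CO3, MeOH) would give the C16 alcohol F3, and thiocarbonyldiimidazole with DMAP its imidazole-1-carbothioate F4. Barton–McCombie deoxygenation (Bu3SnH, AIBN, toluene, 100 °C) would then give enone 11 directly.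

2. Step 21 (perhydrolysis of the epoxide). Opening at the tertiary C6 may drift toward a free cation, with erosion of configuration at C6 or rearrangement, and the β-hydroxy hydroperoxide formed may fragment under the base of step 22. The fallback sets out from 26 and returns at 28; it introduces the peroxide at C3 first and closes the ring on the epoxide under acid. Epoxy alcohol 26 would be silylated (TBSCl, imidazole) to the epoxy TBS ether F5. Aqueous H2O2 with KOH in MeOH/THF would displace the C3 mesylate with inversion to give the C3 hydroperoxide F6. Catalytic camphorsulfonic acid in CH2Cl2 would then trigger intramolecular 6-exo opening of the epoxide at C6 with inversion, giving the dioxane TBS ether F7. Selective removal of the primary TBS group (HF·pyridine, pyridine, THF, 0 °C) would give diol 28.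

3. Step 24 (Julia–Kocienski union). Addition of the hindered C8 sulfonyl anion to the α-quaternary peroxy aldehyde may be slow, so that self-condensation of the sulfone or base-induced breakdown of the peroxide takes over. The fallback sets out from 14 and returns at 31; it uses a phosphorus ylide in place of the sulfone. ent-Drimenol 14 would be converted (I2, PPh3, imidazole) into the C8 iodide F8 and then (PPh3, MeCN, reflux) into the triphenylphosphonium iodide F9. Its ylide (NaHMDS, THF, −78 °C) would be combined with aldehyde 29 in a Wittig reaction to give mainly the (Z)-C7=C8 alkene F10, which diimide under the conditions of step 25 would reduce to 31.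

**Further compounds**

F1 | step 7 | (5S,6R)-2,6-dimethyl-6-(prop-2-en-1-yl)-5-{2-[(trimethylsilyl)oxy]propan-2-yl}cyclohex-2-en-1-one | O=C1C(C)=CC[C@H](C(C)(C)O[Si](C)(C)C)[C@@]1(C)CC=C
F2 | step 7 | (4aR,8aR)-4,4,7,8a-tetramethyl-8-oxo-1,2,3,4,4a,5,8,8a-octahydronaphthalen-2-yl formate (C16 epimers) | O=C1C(C)=CC[C@@H]2C(C)(C)CC(OC=O)C[C@@]12C
F3 | step 7 | (4aR,8aR)-7-hydroxy-2,5,5,8a-tetramethyl-4a,5,6,7,8,8a-hexahydronaphthalen-1(4H)-one (C16 epimers) | O=C1C(C)=CC[C@@H]2C(C)(C)CC(O)C[C@@]12C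
F4 | step 7 | O-[(4aR,8aR)-4,4,7,8a-tetramethyl-8-oxo-1,2,3,4,4a,5,8,8a-octahydronaphthalen-2-yl] 1H-imidazole-1-carbothioate | O=C1C(C)=CC[C@@H]2C(C)(C)CC(OC(=S)n3ccnc3)C[C@@]12C
F5 | step 21 | (2R,3R)-5-[(2S,3S)-3-{[(tert-butyldimethylsilyl)oxy]methyl}-2-methyloxiran-2-yl]-1-[(tert-butyldiphenylsilyl)oxy]-2-methylpentan-3-yl methanesulfonate | CC(C)(C)[Si](c1ccccc1)(c1ccccc1)OC[C@@H](C)[C@H](OS(C)(=O)=O)CC[C@]1(C)O[C@H]1CO[Si](C)(C)C(C)(C)C
F6 | step 21 | C3 hydroperoxide (C3 inverted) of the epoxy TBS ether: tert-butyl{[(2S,3S)-3-{(3S,4R)-5-[(tert-butyldiphenylsilyl)oxy]-3-hydroperoxy-4-methylpentyl}-3-methyloxiran-2-yl]methoxy}dimethylsilane | CC(C)(C)[Si](c1ccccc1)(c1ccccc1)OC[C@@H](C)[C@@H](OO)CC[C@]1(C)O[C@H]1CO[Si](C)(C)C(C)(C)C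
F7 | step 21 | (1S)-2-[(tert-butyldimethylsilyl)oxy]-1-[(3R,6S)-6-{(2R)-1-[(tert-butyldiphenylsilyl)oxy]propan-2-yl}-3-methyl-1,2-dioxan-3-yl]ethan-1-ol | CC(C)(C)[Si](c1ccccc1)(c1ccccc1)OC[C@@H](C)[C@@H]1CC[C@@](C)(OO1)[C@@H](O)CO[Si](C)(C)C(C)(C)C
F8 | step 24 | (1R,4aR,8aR)-1-(iodomethyl)-2,5,5,8a-tetramethyl-1,4,4a,5,6,7,8,8a-octahydronaphthalene | IC[C@@H]1C(C)=CC[C@@H]2C(C)(C)CCC[C@@]12C
F9 | step 24 | triphenyl{[(1R,4aR,8aR)-2,5,5,8a-tetramethyl-1,4,4a,5,6,7,8,8a-octahydronaphthalen-1-yl]methyl}phosphonium iodide | c1ccccc1[P+](c1ccccc1)(c1ccccc1)C[C@@H]1C(C)=CC[C@@H]2C(C)(C)CCC[C@@]12C.[I-]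
F10 | step 24 | (Z)-C7=C8 isomer of 30 | CC(C)(C)[Si](c1ccccc1)(c1ccccc1)OC[C@@H](C)[C@@H]1CC[C@](C)(/C=C\[C@@H]2C(C)=CC[C@@H]3C(C)(C)CCC[C@@]23C)OO1
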